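**Retrosynthetic overview**
1. Target ⇐ quinidine-mediated methanolysis of the meso cyclobutane-1,2-dicarboxylic anhydride (sets the absolute configuration; the cis ring fusion fixes both CH centres).
2. Anhydride ⇐ cyclobutane acid/tert-butyl ester ⇐ Wolff ring contraction of a 3-diazo-2-oxocyclopentane-1-carboxylate (key step: the ring C=O carbon is extruded and becomes the second carboxyl).
3. Cyclopentanone ⇐ reductive β,β'-coupling/Dieckmann cascade of two enoate arms stacked on naphthalene-1,8-diol, a recoverable bis-ester protecting group and template (sets the two quaternary centres syn).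
4. Tethered bis-enoate ⇐ Wittig olefination of biacetyl with the bromoacetate arms, double pyranone annulation with methylmalonyl dichloride (one molecule per arm), O-methylation.
5. Ring order: two pyranones → cyclopentanone → cyclobutane (by contraction) → anhydride (opened last).

Pyr = 4-methoxy-3-methyl-2-oxo-2H-pyran-6-yl (bonded through C6).

Assumption: methylmalonyl dichloride is bought (it is also made from methylmalonic acid and SOCl2); the chiral intermediates between the reductive coupling and the anhydride are racemic and drawn as one enantiomer; the sense of the final desymmetrisation is taken by analogy with known meso-anhydride openings.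

Step 1
Reactants: 1 bromoacetyl bromide
Product: 2 naphthalene-1,8-diyl bis(2-bromoacetate)
Conditions: naphthalene-1,8-diol (1 equiv), 1 (2.2 equiv), pyridine (2.4 equiv), CH2Cl2, 0 °C → rt
Reagents that add atoms: naphthalene-1,8-diol, Oc1cccc2cccc(O)c12
Why: O-acylation of the peri-diol by two molecules of the acid bromide (pyridine takes up HBr) puts both bromoacetate arms on a rigid 1,8-naphthalenediyl bis-ester, a recoverable carboxyl protecting group that later holds the two enoate arms stacked; no stereocentre is formed.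

Step 2
Reactants: 2 naphthalene-1,8-diyl bis(2-bromoacetate); 3 butane-2,3-dione (biacetyl)
Product: 6 naphthalene-1,8-diyl bis[(2E)-3-methyl-4-oxopent-2-enoate], via bis-phosphonium dibromide 4 (not isolated), via bis-ylide 5 (not isolated)
Conditions: PPh3 (2.1 equiv), PhMe, rt; then Et3N (2.2 equiv), 3 (6 equiv), CH2Cl2, 0 °C → rt
Reagents that add atoms: none
Why: Double Wittig olefination: the ester-stabilised ylide on each arm attacks one carbonyl of the reactive 1,2-diketone (two molecules of biacetyl are consumed, and the excess ensures each reacts once) and gives the E-enoate on both arms (acetyl trans to the ester), the normal outcome for stabilised ylides.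

Step 3
Reactants: 6 naphthalene-1,8-diyl bis[(2E)-3-methyl-4-oxopent-2-enoate]; 7 2-methylpropanedioyl dichloride (methylmalonyl dichloride)
Product: 9 naphthalene-1,8-diyl bis[(2E)-3-(4-hydroxy-3-methyl-2-oxo-2H-pyran-6-yl)but-2-enoate], via bis-silyl dienol ether 8 (not isolated)
Conditions: TMSOTf (2.3 equiv), Et3N (3 equiv), CH2Cl2, 0 °C; evaporate, pentane trituration; then Et2O, 7 (2.2 equiv), −78 °C → rt
Reagents that add atoms: none
Why: Double annulation that consumes two molecules of 7, one per methyl ketone: soft enolisation of both acetyl groups gives the bis(2-silyloxydiene) 8, each diene terminus is C-acylated by one molecule of 7, and each enol oxygen then closes on the second acid chloride of the same malonyl unit (silyl enol ether acylation–lactonisation, the malonyl dichloride route to 3-substituted 4-hydroxy-2-pyranones), so that every pyranone takes its C2, C3, C4 and 3-methyl from one molecule of 7; the E-enoates and aryl esters tolerate the acidic medium and no stereocentre is formed.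

Step 4
Reactants: 9 naphthalene-1,8-diyl bis[(2E)-3-(4-hydroxy-3-methyl-2-oxo-2H-pyran-6-yl)but-2-enoate]
Product: 10 naphthalene-1,8-diyl bis[(2E)-3-Pyr-but-2-enoate]
Conditions: Me2SO4 (2.4 equiv), K2CO3 (2.4 equiv), acetone, rt
Reagents that add atoms: dimethyl sulfate, COS(=O)(=O)OC
Why: Williamson-type O-methylation of the acidic 4-hydroxy-2-pyranones gives the 4-methoxy-2-pyranones in preference to the 2-methoxy-4-pyranone isomers, and the mild anhydrous base leaves the aryl enoates intact.

Step 5
Reactants: 10 naphthalene-1,8-diyl bis[(2E)-3-Pyr-but-2-enoate]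
Product: 13 tert-butyl cis-4,5-dimethyl-2-oxo-4,5-di-Pyr-cyclopentane-1-carboxylate (racemic; Pyr groups syn; C1 epimers and enol), via macrocyclic bis-enolate 11 (not isolated), via aryl keto ester 12 (not isolated)
Conditions: SmI2 (2.2 equiv), HMPA (8 equiv), THF, −78 → 0 °C; then t-BuOH (30 equiv), 60 °C; aq. HCl work-up
Reagents that add atoms: tert-butanol, CC(C)(C)O
Why: Proposed new method: one-electron reduction of one enoate arm gives a radical anion held cofacially (about 3.5 Å) over the second arm by the peri-diester, and because both E-arms are locked s-cis by allylic 1,3-strain between the β-methyl and the ester oxygen, the two stacked β-carbons bond with unlike faces opposed, which fixes the two quaternary centres as the meso pair with the Pyr groups syn; a second electron gives the macrocyclic bis-enolate 11, transannular Dieckmann condensation on the activated aryl ester closes cyclopentanone 12, and the aryl β-keto ester is exchanged for the tert-butyl ester through its acylketene; the closest known reaction types are the SmI2 or cathodic hydrodimerisation of cinnamates with in situ Dieckmann closure (which, untethered, favours the racemic trans pair) and the 1,8-naphthalenediol-templated photodimerisation of cinnamates to β-truxinates.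

Step 6
Reactants: 13 tert-butyl cis-4,5-dimethyl-2-oxo-4,5-di-Pyr-cyclopentane-1-carboxylate
Product: 15 tert-butyl cis-3-diazo-4,5-dimethyl-2-oxo-4,5-di-Pyr-cyclopentane-1-carboxylate (racemic; Pyr groups syn), via trifluoroacetyl ketone 14 (not isolated)
Conditions: LiN(iPr)2 (2.2 equiv), THF, −78 °C; CF3CO2CH2CF3 (1.3 equiv); aq. HCl work-up; then MsN3 (1.2 equiv), Et3N (1.5 equiv), H2O (1 equiv), MeCN, rt
Reagents that add atoms: methanesulfonyl azide, CS(=O)(=O)N=[N+]=[N-]
Why: The β-keto ester dianion is acylated only at its terminal α'-carbon (C3), and the resulting trifluoroacetyl 1,3-diketone, by far the most acidic site, undergoes detrifluoroacetylative Regitz diazo transfer (Danheiser protocol) to the α'-diazo ketone; the quaternary centres are untouched.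

Step 7
Reactants: 15 tert-butyl cis-3-diazo-4,5-dimethyl-2-oxo-4,5-di-Pyr-cyclopentane-1-carboxylate
Product: 17 2-(tert-butoxycarbonyl)-3,4-dimethyl-3,4-di-Pyr-cyclobutane-1-carboxylic acid (racemic; Pyr groups syn; CH epimers), via ketene 16 (not isolated)
Conditions: hν (440 nm LEDs), THF/H2O 10:1, rt
Reagents that add atoms: water, O
Why: Photochemical Wolff rearrangement: loss of N2 with 1,2-shift of the ester-bearing ring carbon from the carbonyl carbon to the diazo carbon contracts the cyclopentanone to a cyclobutylketene (the former ring ketone carbon becomes exocyclic), which water captures as the acid; 440 nm light is not absorbed by the pyranones, the quaternary centres are not involved, and the two CH centres (epimer mixture) are set in step 8.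

Step 8
Reactants: 17 2-(tert-butoxycarbonyl)-3,4-dimethyl-3,4-di-Pyr-cyclobutane-1-carboxylic acid
Product: 19 (1R,5S,6R,7S)-6,7-dimethyl-6,7-di-Pyr-3-oxabicyclo[3.2.0]heptane-2,4-dione (meso; Pyr groups exo; methyls endo), via diacid 18 (not isolated)
Conditions: TFA/CH2Cl2 1:1, rt; evaporate; then Ac2O, NaOAc (0.2 equiv), 120 °C
Reagents that add atoms: none
Why: Acidolysis of the tert-butyl ester, then dehydrative cyclisation under equilibrating conditions: only a cis-diacid can close the five-membered anhydride and the CH centres epimerise through mixed-anhydride enols, so all epimers funnel to the cis-fused anhydride that carries the stacked Pyr groups on the convex face and the methyls on the concave face, which fixes both CH centres in the meso compound.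

Step 9
Reactants: 19 (1R,5S,6R,7S)-6,7-dimethyl-6,7-di-Pyr-3-oxabicyclo[3.2.0]heptane-2,4-dione
Product: 20 (1S,2R,3S,4R)-2-(methoxycarbonyl)-3,4-dimethyl-3,4-bis(4-methoxy-3-methyl-2-oxo-2H-pyran-6-yl)cyclobutane-1-carboxylic acid (CNP0481603.1)
Conditions: quinidine (1.1 equiv), MeOH (3 equiv), PhMe, −55 °C; aq. HCl wash
Reagents that add atoms: methanol, CO
Why: Cinchona-alkaloid-mediated desymmetrising methanolysis of a meso anhydride (general-base delivery of methanol to one of the two enantiotopic carbonyls) gives the hemiester as a single enantiomer and so sets the absolute configuration, the sense with quinidine being assigned by analogy with other bicyclic meso anhydrides (quinine gives the antipode); at −55 °C no centre epimerises.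

**Compound list** (Pyr = 4-methoxy-3-methyl-2-oxo-2H-pyran-6-yl)

1 | bromoacetyl bromide | BrCC(Br)=O | starting material
2 | naphthalene-1,8-diyl bis(2-bromoacetate) | O=C(CBr)Oc1cccc2cccc(OC(=O)CBr)c12 | intermediate
3 | butane-2,3-dione (biacetyl) | CC(=O)C(C)=O | starting material
4 | [naphthalene-1,8-diylbis(oxy)]bis(2-oxoethane-2,1-diyl)bis(triphenylphosphonium) dibromide (formed in situ) | [Br-].[Br-].O=C(C[P+](c1ccccc1)(c1ccccc1)c1ccccc1)Oc1cccc2cccc(OC(=O)C[P+](c3ccccc3)(c3ccccc3)c3ccccc3)c12 | intermediate
5 | naphthalene-1,8-diyl bis[2-(triphenyl-λ5-phosphanylidene)acetate] (bis-ylide, formed in situ) | O=C(C=P(c1ccccc1)(c1ccccc1)c1ccccc1)Oc1cccc2cccc(OC(=O)C=P(c3ccccc3)(c3ccccc3)c3ccccc3)c12 | intermediate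
6 | naphthalene-1,8-diyl bis[(2E)-3-methyl-4-oxopent-2-enoate] | O=C(/C=C(\C)C(C)=O)Oc1cccc2cccc(OC(=O)/C=C(\C)C(C)=O)c12 | intermediate
7 | 2-methylpropanedioyl dichloride (methylmalonyl dichloride) | CC(C(Cl)=O)C(Cl)=O | starting material
8 | naphthalene-1,8-diyl bis{(2E)-3-methyl-4-[(trimethylsilyl)oxy]penta-2,4-dienoate} (formed in situ) | O=C(/C=C(\C)C(=C)O[Si](C)(C)C)Oc1cccc2cccc(OC(=O)/C=C(\C)C(=C)O[Si](C)(C)C)c12 | intermediate
9 | naphthalene-1,8-diyl bis[(2E)-3-(4-hydroxy-3-methyl-2-oxo-2H-pyran-6-yl)but-2-enoate] | O=C(/C=C(\C)c1cc(O)c(C)c(=O)o1)Oc1cccc2cccc(OC(=O)/C=C(\C)c3cc(O)c(C)c(=O)o3)c12 | intermediate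
10 | naphthalene-1,8-diyl bis[(2E)-3-Pyr-but-2-enoate] | O=C(/C=C(\C)c1cc(OC)c(C)c(=O)o1)Oc1cccc2cccc(OC(=O)/C=C(\C)c3cc(OC)c(C)c(=O)o3)c12 | intermediate
11 | meso macrocyclic bis(ester enolate) of the tethered hydrodimer, bound to trivalent samarium and drawn as the dianion (Pyr groups syn; formed in situ) | [O-]C1=C[C@@](C)(c2cc(OC)c(C)c(=O)o2)[C@@](C)(c2cc(OC)c(C)c(=O)o2)C=C([O-])Oc2cccc3cccc(O1)c23 | intermediate
12 | 8-hydroxynaphthalen-1-yl cis-4,5-dimethyl-2-oxo-4,5-di-Pyr-cyclopentane-1-carboxylate (racemic; Pyr groups syn; formed in situ as its samarium enolate) | Oc1cccc2cccc(OC(=O)C3C(=O)C[C@@](C)(c4cc(OC)c(C)c(=O)o4)[C@@]3(C)c3cc(OC)c(C)c(=O)o3)c12 | intermediate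
13 | tert-butyl cis-4,5-dimethyl-2-oxo-4,5-di-Pyr-cyclopentane-1-carboxylate (racemic; Pyr groups syn; C1 epimers and enol) | CC(C)(C)OC(=O)C1C(=O)C[C@@](C)(c2cc(OC)c(C)c(=O)o2)[C@@]1(C)c1cc(OC)c(C)c(=O)o1 | intermediate
14 | tert-butyl cis-4,5-dimethyl-2-oxo-4,5-di-Pyr-3-(trifluoroacetyl)cyclopentane-1-carboxylate (racemic; formed in situ) | CC(C)(C)OC(=O)C1C(=O)C(C(=O)C(F)(F)F)[C@@](C)(c2cc(OC)c(C)c(=O)o2)[C@@]1(C)c1cc(OC)c(C)c(=O)o1 | intermediate
15 | tert-butyl cis-3-diazo-4,5-dimethyl-2-oxo-4,5-di-Pyr-cyclopentane-1-carboxylate (racemic; Pyr groups syn) | CC(C)(C)OC(=O)C1C(=O)C(=[N+]=[N-])[C@@](C)(c2cc(OC)c(C)c(=O)o2)[C@@]1(C)c1cc(OC)c(C)c(=O)o1 | intermediate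
16 | tert-butyl cis-3,4-dimethyl-2-(oxomethylidene)-3,4-di-Pyr-cyclobutane-1-carboxylate (ketene; racemic; formed in situ) | CC(C)(C)OC(=O)C1C(=C=O)[C@@](C)(c2cc(OC)c(C)c(=O)o2)[C@@]1(C)c1cc(OC)c(C)c(=O)o1 | intermediate
17 | 2-(tert-butoxycarbonyl)-3,4-dimethyl-3,4-di-Pyr-cyclobutane-1-carboxylic acid (racemic; Pyr groups syn; mixture of CH epimers) | CC(C)(C)OC(=O)C1C(C(=O)O)[C@@](C)(c2cc(OC)c(C)c(=O)o2)[C@@]1(C)c1cc(OC)c(C)c(=O)o1 | intermediate
18 | 3,4-dimethyl-3,4-di-Pyr-cyclobutane-1,2-dicarboxylic acid (Pyr groups syn; CH epimers; formed in situ) | OC(=O)C1C(C(=O)O)[C@@](C)(c2cc(OC)c(C)c(=O)o2)[C@@]1(C)c1cc(OC)c(C)c(=O)o1 | intermediate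
19 | (1R,5S,6R,7S)-6,7-dimethyl-6,7-di-Pyr-3-oxabicyclo[3.2.0]heptane-2,4-dione (meso; Pyr groups exo, methyls endo) | O=C3[C@@H]1[C@H](C(=O)O3)[C@@](C)(c2cc(OC)c(C)c(=O)o2)[C@@]1(C)c1cc(OC)c(C)c(=O)o1 | intermediate
20 | (1S,2R,3S,4R)-2-(methoxycarbonyl)-3,4-dimethyl-3,4-bis(4-methoxy-3-methyl-2-oxo-2H-pyran-6-yl)cyclobutane-1-carboxylic acid | COC(=O)[C@@H]1[C@H](C(=O)O)[C@@](C)(c2cc(OC)c(C)c(=O)o2)[C@@]1(C)c1cc(OC)c(C)c(=O)o1 | target

**Step count and risks**

Total step count: 9. Longest linear sequence: 9 steps (1 → 20).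

The three steps most likely to fail:

Step 3, the double pyranone annulation on the tethered substrate. The silyloxydienes or 7 may self-condense, and two annulations must succeed on one molecule. The fallback builds the pyranone on the small diketone first and olefinates afterwards. Setting out from 3, TMSOTf/Et3N gives 3-[(trimethylsilyl)oxy]but-3-en-2-one F1, which closes with 7 to 6-acetyl-4-hydroxy-3-methyl-2H-pyran-2-one F2. Me2SO4/K2CO3 then gives 6-acetyl-4-methoxy-3-methyl-2H-pyran-2-one F3. Wittig olefination of two equivalents of F3 with bis-ylide 5 (made from 2 as in step 2; PhMe, 80 °C; the E,E isomer is separated) comes back to the route at 10.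

Step 5, the proposed new step. The risks are reduction or coupling at the pyranone ring, simple saturation of the arms, and incomplete Dieckmann closure. The fallback uses known chemistry without the tether. Setting out from 10, KOtBu in t-BuOH transesterifies the aryl esters and frees the monomer tert-butyl (2E)-3-Pyr-but-2-enoate F4. Hydrodimerisation of F4 with SmI2/HMPA/t-BuOH (the known SmI2-promoted reductive β,β-coupling of α,β-unsaturated esters) gives the hydrodimer as a mixture of diastereomers. From this mixture the meso isomer di-tert-butyl (3R,4S)-3,4-dimethyl-3,4-di-Pyr-hexanedioate F5 is separated by chromatography or crystallisation. Dieckmann condensation of F5 with KOtBu in THF comes back to the route at 13. The price is the loss of the racemic diastereomer, which is expected to be the major one.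

Step 6, the α'-diazo transfer. The sulfonyl azide may also attack the acidic C1–H of the β-keto ester, which leads to ring opening, and the acylation site lies next to a quaternary carbon. The fallback avoids sulfonyl azides. Setting out from 13, the dianion (LiN(iPr)2) is nitrosated at C3 with isoamyl nitrite to the α'-oximino ketone tert-butyl cis-3-(hydroxyimino)-4,5-dimethyl-2-oxo-4,5-di-Pyr-cyclopentane-1-carboxylate F6. The Forster reaction (NH2Cl from NH3 and NaOCl) then converts the oxime into the diazo ketone and comes back to the route at 15.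

Further compounds
F1 | step 3 | 3-[(trimethylsilyl)oxy]but-3-en-2-one | C=C(O[Si](C)(C)C)C(C)=O
F2 | step 3 | 6-acetyl-4-hydroxy-3-methyl-2H-pyran-2-one | CC(=O)c1cc(O)c(C)c(=O)o1
F3 | step 3 | 6-acetyl-4-methoxy-3-methyl-2H-pyran-2-one | CC(=O)c1cc(OC)c(C)c(=O)o1
F4 | step 5 | tert-butyl (2E)-3-(4-methoxy-3-methyl-2-oxo-2H-pyran-6-yl)but-2-enoate | CC(C)(C)OC(=O)/C=C(\C)c1cc(OC)c(C)c(=O)o1
F5 | step 5 | di-tert-butyl (3R,4S)-3,4-dimethyl-3,4-bis(4-methoxy-3-methyl-2-oxo-2H-pyran-6-yl)hexanedioate (meso) | CC(C)(C)OC(=O)C[C@@](C)(c1cc(OC)c(C)c(=O)o1)[C@@](C)(c1cc(OC)c(C)c(=O)o1)CC(=O)OC(C)(C)C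
F6 | step 6 | tert-butyl cis-3-(hydroxyimino)-4,5-dimethyl-4,5-bis(4-methoxy-3-methyl-2-oxo-2H-pyran-6-yl)-2-oxocyclopentane-1-carboxylate (racemic; pyranonyl groups syn) | CC(C)(C)OC(=O)C1C(=O)C(=NO)[C@@](C)(c2cc(OC)c(C)c(=O)o2)[C@@]1(C)c1cc(OC)c(C)c(=O)o1
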